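Retrosynthesis: the six O-benzyl groups are removed last. Before that the ester C–O bond between the C4 cinnamic acid and the (R)-lactate alcohol is cut, then the C2–C3 bond of the dihydrofuran, then the aryl–CH2 bond of the arylacetate, the acrylate C=C and the ArO–CH2Ar bond.
Enabling feature: C2 is benzylic and bonded to O1 and to the catechol ring (ring B), and C3 bears the benzo ring (ring A) and a carboxyl. This is the imprint of an aryl(alkoxycarbonyl)carbene centred on C3 that has inserted into a benzylic C–H of an aryl benzyl ether sitting ortho on ring A.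
Forward: ring A is brominated, etherified with the ring B benzyl unit, olefinated and cross-coupled to an arylacetate. Diazo transfer and rhodium carbene C–H insertion then close the dihydrofuran, the only ring made. The side chain is esterified on afterwards and all benzyl groups fall in one operation.
Stereochemistry: C2 comes from the chiral dirhodium carboxylate (kinetic cis ester), C3 is then set trans by base equilibration against C2, and the side-chain centre is carried over from (R)-danshensu.

Key step: step 6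

Assumption: in the closest analogues of this insertion the (S)-tert-leucinate-derived dirhodium catalysts are taken to lead to the 2R series, so the 2S series is assigned to Rh2(R-PTTL)4; if the first run shows the opposite sense, step 6 is run with Rh2(S-PTTL)4 and nothing else changes.

Step 1
Reactants: 1 4-(benzyloxy)-3-hydroxybenzaldehyde
Product: 2 4-(benzyloxy)-2-bromo-3-hydroxybenzaldehyde
Conditions: Br2 (1.05 equiv), NaOAc, Fe powder (cat.), AcOH, rt
Reagents that add atoms: bromine, BrBr
Why: Electrophilic aromatic bromination of isovanillin-type phenols is known to go to C2, ortho to the free hydroxyl and next to the formyl group, and the acetate buffer should keep the benzyl ether from acid cleavage.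

Step 2
Reactants: 2 4-(benzyloxy)-2-bromo-3-hydroxybenzaldehyde; 3 3,4-bis(benzyloxy)benzyl chloride
Product: 4 4-(benzyloxy)-3-{[3,4-bis(benzyloxy)benzyl]oxy}-2-bromobenzaldehyde
Conditions: K2CO3, Bu4NI (cat.), DMF, 60 °C
Reagents that add atoms: none
Why: Williamson ether synthesis, in which the potassium phenoxide displaces the iodide-activated benzylic chloride and no other nucleophile is present.

Step 3
Reactants: 4 4-(benzyloxy)-3-{[3,4-bis(benzyloxy)benzyl]oxy}-2-bromobenzaldehyde; 5 tert-butyl (triphenylphosphoranylidene)acetate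
Product: 6 tert-butyl (E)-3-[4-(benzyloxy)-3-{[3,4-bis(benzyloxy)benzyl]oxy}-2-bromophenyl]acrylate
Conditions: toluene, 80 °C
Reagents that add atoms: none
Why: Wittig olefination with a stabilised ylide should give the E-cinnamate and leaves the aryl bromide and the benzyl ethers untouched.

Step 4
Reactants: 6 tert-butyl (E)-3-[4-(benzyloxy)-3-{[3,4-bis(benzyloxy)benzyl]oxy}-2-bromophenyl]acrylate; 7 benzyl bromoacetate
Product: 9 benzyl 2-[3-(benzyloxy)-2-{[3,4-bis(benzyloxy)benzyl]oxy}-6-[(E)-3-tert-butoxy-3-oxoprop-1-en-1-yl]phenyl]acetate, via benzyl (bromozincio)acetate 8 (not isolated)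
Conditions: 7, Zn dust (TMSCl-activated), THF, rt; then 6, Pd2(dba)3 (2.5 mol %), XPhos (10 mol %), THF, 60 °C
Reagents that add atoms: none
Why: Negishi-type alpha-arylation with a Reformatsky reagent, in which zerovalent palladium carrying the bulky biaryl phosphine enters the hindered C–Br bond, the zinc enolate transmetalates and reductive elimination gives the arylacetate, while the weakly basic zinc reagent should tolerate both esters and not add to the cinnamate.

Step 5
Reactants: 9 benzyl 2-[3-(benzyloxy)-2-{[3,4-bis(benzyloxy)benzyl]oxy}-6-[(E)-3-tert-butoxy-3-oxoprop-1-en-1-yl]phenyl]acetate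
Product: 10 benzyl 2-diazo-2-[3-(benzyloxy)-2-{[3,4-bis(benzyloxy)benzyl]oxy}-6-[(E)-3-tert-butoxy-3-oxoprop-1-en-1-yl]phenyl]acetate
Conditions: p-ABSA (1.3 equiv), DBU (1.5 equiv), MeCN, 0 °C → rt; used at once
Reagents that add atoms: 4-acetamidobenzenesulfonyl azide (p-ABSA), CC(=O)Nc1ccc(cc1)S(=O)(=O)N=[N+]=[N-]
Why: Regitz diazo transfer, in which DBU deprotonates the benzylic arylacetate position and the enolate takes the N2 unit from the sulfonyl azide, is the standard route to aryldiazoacetates, and cold work-up with immediate use should keep the diazo group from reacting thermally with the neighbouring acrylate.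

Step 6
Reactants: 10 benzyl 2-diazo-2-[3-(benzyloxy)-2-{[3,4-bis(benzyloxy)benzyl]oxy}-6-[(E)-3-tert-butoxy-3-oxoprop-1-en-1-yl]phenyl]acetate
Product: 11 benzyl (2S,3R)-7-(benzyloxy)-2-[3,4-bis(benzyloxy)phenyl]-4-[(E)-3-tert-butoxy-3-oxoprop-1-en-1-yl]-2,3-dihydro-1-benzofuran-3-carboxylate (cis)
Conditions: Rh2(R-PTTL)4 [dirhodium tetrakis(N-phthaloyl-(R)-tert-leucinate), 1 mol %], toluene, slow addition of 10, −78 → −40 °C
Reagents that add atoms: none
Why: The dirhodium tetracarboxylate (divalent rhodium) expels N2 from 10 to give a donor–acceptor rhodium carbene at the future C3, which inserts into a benzylic C–H of the ortho ArCH2O group through a concerted three-centre transition state with hydride-transfer character, forming the C2–C3 bond. The closest known reaction type is the enantioselective intramolecular C–H insertion of aryldiazoacetates into benzylic ether C–H bonds under phthalimido-amino-acid dirhodium catalysts, which gives cis-2-aryl-2,3-dihydrobenzofuran-3-carboxylates. The dihydrofuran ring closes by 1,5-insertion through a five-membered transition state made up of the carbene carbon, C3a, C7a, O1 and C2. C2 is controlled by the pocket of the four N-phthaloyl-(R)-tert-leucinate ligands, which selects one of the two enantiotopic benzylic hydrogens, and C3 is set in the same event, the concerted insertion placing ring B and the ester on the same face to give the kinetic (2S,3R) cis ester. The step needs site selectivity and chemoselectivity: the reacting C–H is the only one activated by both O1 and the electron-rich 3,4-bis(benzyloxy)phenyl ring that can reach the carbene through a five-membered geometry, the other benzylic ether C–H bonds being out of intramolecular reach. The acrylate is electron-poor and could be captured only by forming a strained small ring, so it should stay a spectator, and low temperature with slow addition suppresses carbene dimerisation.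

Step 7
Reactants: 11 benzyl (2S,3R)-7-(benzyloxy)-2-[3,4-bis(benzyloxy)phenyl]-4-[(E)-3-tert-butoxy-3-oxoprop-1-en-1-yl]-2,3-dihydro-1-benzofuran-3-carboxylate (cis)
Product: 12 benzyl (2S,3S)-7-(benzyloxy)-2-[3,4-bis(benzyloxy)phenyl]-4-[(E)-3-tert-butoxy-3-oxoprop-1-en-1-yl]-2,3-dihydro-1-benzofuran-3-carboxylate (trans)
Conditions: DBU (0.3 equiv), CH2Cl2, rt
Reagents that add atoms: none
Why: Base-mediated epimerisation through the ester enolate, since C3–H is alpha to the ester and benzylic, should equilibrate the cis ester to the more stable trans isomer with ring B and the ester on opposite faces, which sets C3 as S while the non-acidic C2 stays as formed.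

Step 8
Reactants: 12 benzyl (2S,3S)-7-(benzyloxy)-2-[3,4-bis(benzyloxy)phenyl]-4-[(E)-3-tert-butoxy-3-oxoprop-1-en-1-yl]-2,3-dihydro-1-benzofuran-3-carboxylate (trans)
Product: 13 (E)-3-[(2S,3S)-7-(benzyloxy)-3-[(benzyloxy)carbonyl]-2-[3,4-bis(benzyloxy)phenyl]-2,3-dihydro-1-benzofuran-4-yl]acrylic acid
Conditions: TFA/CH2Cl2 (1:4), 0 °C
Reagents that add atoms: none
Why: Acidolysis of the tert-butyl ester by loss of isobutene in cold dilute TFA should be selective over the benzyl ethers and the benzyl ester, and the adjacent electron-withdrawing ester should hold the C2–O1 bond against ionisation.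

Step 9
Reactants: 14 (R)-3-(3,4-dihydroxyphenyl)lactic acid (danshensu)
Product: 15 methyl (2R)-3-(3,4-dihydroxyphenyl)-2-hydroxypropanoate
Conditions: MeOH, conc. H2SO4 (cat.), 55 °C
Reagents that add atoms: methanol, CO
Why: Fischer esterification in methanol under acid catalysis converts only the carboxylic acid and touches neither the stereocentre nor the catechol.

Step 10
Reactants: 15 methyl (2R)-3-(3,4-dihydroxyphenyl)-2-hydroxypropanoate
Product: 16 methyl (2R)-3-[3,4-bis(benzyloxy)phenyl]-2-hydroxypropanoate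
Conditions: BnBr (2.1 equiv), K2CO3, acetone, 50 °C
Reagents that add atoms: benzyl bromide, BrCc1ccccc1
Why: Williamson benzylation with K2CO3 should alkylate only the two phenols, which are far more acidic than the secondary alcohol, and the base is too weak to enolise the alpha-hydroxy ester, so the R centre is kept.

Step 11
Reactants: 13 (E)-3-[(2S,3S)-7-(benzyloxy)-3-[(benzyloxy)carbonyl]-2-[3,4-bis(benzyloxy)phenyl]-2,3-dihydro-1-benzofuran-4-yl]acrylic acid; 16 methyl (2R)-3-[3,4-bis(benzyloxy)phenyl]-2-hydroxypropanoate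
Product: 17 benzyl (2S,3S)-7-(benzyloxy)-2-[3,4-bis(benzyloxy)phenyl]-4-[(E)-3-{[(2R)-3-[3,4-bis(benzyloxy)phenyl]-1-methoxy-1-oxopropan-2-yl]oxy}-3-oxoprop-1-en-1-yl]-2,3-dihydro-1-benzofuran-3-carboxylate
Conditions: EDC·HCl (1.5 equiv), DMAP (0.2 equiv), CH2Cl2, 0 °C → rt
Reagents that add atoms: none
Why: Steglich esterification, in which the carbodiimide activates the cinnamic acid and DMAP passes the acyl group to the secondary alcohol with retention at the carbinol carbon, should leave the C3 benzyl ester and all ethers inert.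

Step 12
Reactants: 17 benzyl (2S,3S)-7-(benzyloxy)-2-[3,4-bis(benzyloxy)phenyl]-4-[(E)-3-{[(2R)-3-[3,4-bis(benzyloxy)phenyl]-1-methoxy-1-oxopropan-2-yl]oxy}-3-oxoprop-1-en-1-yl]-2,3-dihydro-1-benzofuran-3-carboxylate
Product: 18 (2S,3S)-2-(3,4-dihydroxyphenyl)-4-[(E)-3-{[(2R)-3-(3,4-dihydroxyphenyl)-1-methoxy-1-oxopropan-2-yl]oxy}-3-oxoprop-1-en-1-yl]-7-hydroxy-2,3-dihydro-1-benzofuran-3-carboxylic acid (CNP0120702.1)
Conditions: BCl3 (12 equiv), pentamethylbenzene (18 equiv), CH2Cl2, −78 → 0 °C; aq. NaH2PO4 quench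
Reagents that add atoms: none
Why: Lewis-acid debenzylation with a non-basic cation scavenger, in which BCl3 binds each benzyl oxygen and the benzyl cation passes to pentamethylbenzene in a Friedel–Crafts alkylation, should cleave the five aryl benzyl ethers cold and the benzyl ester on warming while the alkene, the methyl ester, the side-chain ester and the three stereocentres stay intact.

Compound list
1 | 4-(benzyloxy)-3-hydroxybenzaldehyde | O=Cc1ccc(OCc2ccccc2)c(O)c1 | starting material
2 | 4-(benzyloxy)-2-bromo-3-hydroxybenzaldehyde | O=Cc1ccc(OCc2ccccc2)c(O)c1Br | intermediate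
3 | 3,4-bis(benzyloxy)benzyl chloride | ClCc1ccc(OCc2ccccc2)c(OCc2ccccc2)c1 | starting material
4 | 4-(benzyloxy)-3-{[3,4-bis(benzyloxy)benzyl]oxy}-2-bromobenzaldehyde | O=Cc1ccc(OCc2ccccc2)c(OCc2ccc(OCc3ccccc3)c(OCc3ccccc3)c2)c1Br | intermediate
5 | tert-butyl (triphenylphosphoranylidene)acetate | CC(C)(C)OC(=O)C=P(c1ccccc1)(c1ccccc1)c1ccccc1 | starting material
6 | tert-butyl (E)-3-[4-(benzyloxy)-3-{[3,4-bis(benzyloxy)benzyl]oxy}-2-bromophenyl]acrylate | CC(C)(C)OC(=O)/C=C/c1ccc(OCc2ccccc2)c(OCc2ccc(OCc3ccccc3)c(OCc3ccccc3)c2)c1Br | intermediate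
7 | benzyl bromoacetate | BrCC(=O)OCc1ccccc1 | starting material
8 | benzyl (bromozincio)acetate (Reformatsky reagent) | Br[Zn]CC(=O)OCc1ccccc1 | intermediate
9 | benzyl 2-[3-(benzyloxy)-2-{[3,4-bis(benzyloxy)benzyl]oxy}-6-[(E)-3-tert-butoxy-3-oxoprop-1-en-1-yl]phenyl]acetate | CC(C)(C)OC(=O)/C=C/c1ccc(OCc2ccccc2)c(OCc2ccc(OCc3ccccc3)c(OCc3ccccc3)c2)c1CC(=O)OCc1ccccc1 | intermediate
10 | benzyl 2-diazo-2-[3-(benzyloxy)-2-{[3,4-bis(benzyloxy)benzyl]oxy}-6-[(E)-3-tert-butoxy-3-oxoprop-1-en-1-yl]phenyl]acetate | CC(C)(C)OC(=O)/C=C/c1ccc(OCc2ccccc2)c(OCc2ccc(OCc3ccccc3)c(OCc3ccccc3)c2)c1C(=[N+]=[N-])C(=O)OCc1ccccc1 | intermediate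
11 | benzyl (2S,3R)-7-(benzyloxy)-2-[3,4-bis(benzyloxy)phenyl]-4-[(E)-3-tert-butoxy-3-oxoprop-1-en-1-yl]-2,3-dihydro-1-benzofuran-3-carboxylate (cis) | CC(C)(C)OC(=O)/C=C/c1ccc(OCc3ccccc3)c2c1[C@@H](C(=O)OCc1ccccc1)[C@@H](c1ccc(OCc3ccccc3)c(OCc3ccccc3)c1)O2 | intermediate
12 | benzyl (2S,3S)-7-(benzyloxy)-2-[3,4-bis(benzyloxy)phenyl]-4-[(E)-3-tert-butoxy-3-oxoprop-1-en-1-yl]-2,3-dihydro-1-benzofuran-3-carboxylate (trans) | CC(C)(C)OC(=O)/C=C/c1ccc(OCc3ccccc3)c2c1[C@H](C(=O)OCc1ccccc1)[C@@H](c1ccc(OCc3ccccc3)c(OCc3ccccc3)c1)O2 | intermediate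
13 | (E)-3-[(2S,3S)-7-(benzyloxy)-3-[(benzyloxy)carbonyl]-2-[3,4-bis(benzyloxy)phenyl]-2,3-dihydro-1-benzofuran-4-yl]acrylic acid | OC(=O)/C=C/c1ccc(OCc3ccccc3)c2c1[C@H](C(=O)OCc1ccccc1)[C@@H](c1ccc(OCc3ccccc3)c(OCc3ccccc3)c1)O2 | intermediate
14 | (R)-3-(3,4-dihydroxyphenyl)lactic acid (danshensu) | O=C(O)[C@@H](Cc1ccc(O)c(O)c1)O | starting material
15 | methyl (2R)-3-(3,4-dihydroxyphenyl)-2-hydroxypropanoate | COC(=O)[C@@H](Cc1ccc(O)c(O)c1)O | intermediate
16 | methyl (2R)-3-[3,4-bis(benzyloxy)phenyl]-2-hydroxypropanoate | COC(=O)[C@@H](Cc1ccc(OCc2ccccc2)c(OCc2ccccc2)c1)O | intermediate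
17 | benzyl (2S,3S)-7-(benzyloxy)-2-[3,4-bis(benzyloxy)phenyl]-4-[(E)-3-{[(2R)-3-[3,4-bis(benzyloxy)phenyl]-1-methoxy-1-oxopropan-2-yl]oxy}-3-oxoprop-1-en-1-yl]-2,3-dihydro-1-benzofuran-3-carboxylate | COC(=O)[C@@H](Cc1ccc(OCc2ccccc2)c(OCc2ccccc2)c1)OC(=O)/C=C/c1ccc(OCc2ccccc2)c2c1[C@H](C(=O)OCc1ccccc1)[C@@H](c1ccc(OCc3ccccc3)c(OCc3ccccc3)c1)O2 | intermediate
18 | (2S,3S)-2-(3,4-dihydroxyphenyl)-4-[(E)-3-{[(2R)-3-(3,4-dihydroxyphenyl)-1-methoxy-1-oxopropan-2-yl]oxy}-3-oxoprop-1-en-1-yl]-7-hydroxy-2,3-dihydro-1-benzofuran-3-carboxylic acid (CNP0120702.1) | COC(=O)[C@@H](Cc1ccc(O)c(O)c1)OC(=O)/C=C/c1ccc(O)c2c1[C@H](C(=O)O)[C@@H](c1ccc(O)c(O)c1)O2 | target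

Total step count: 12 steps.
Longest linear sequence: 10 steps (steps 1 to 8, then 11 and 12, from compound 1); the side-chain branch (steps 9 and 10) joins at step 11.

Steps most likely to fail

Step 6. The acrylate on the second ortho position may twist the aryl group out of the carbene plane, a situation for which the ligand set has no close model, so that the choice between the two benzylic hydrogens and the cis preference are eroded. The fallback sets out from 10 and comes back at 12; it gives up catalyst control of absolute configuration in favour of resolution. Decomposition of 10 with achiral Rh2(OAc)4 (1 mol %, CH2Cl2, 0 °C) should give the racemic cis ester, benzyl (2S*,3R*)-7-(benzyloxy)-2-[3,4-bis(benzyloxy)phenyl]-4-[(E)-3-tert-butoxy-3-oxoprop-1-en-1-yl]-2,3-dihydro-1-benzofuran-3-carboxylate F1, possibly mixed with its trans isomer. DBU in CH2Cl2 then converges the mixture on the racemic trans ester, benzyl (2S*,3S*)-7-(benzyloxy)-2-[3,4-bis(benzyloxy)phenyl]-4-[(E)-3-tert-butoxy-3-oxoprop-1-en-1-yl]-2,3-dihydro-1-benzofuran-3-carboxylate F2. Preparative chromatography on a polysaccharide chiral stationary phase separates 12 from its mirror image, the (2R,3R)-trans ester F3, which is set aside.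

Step 4. The zinc enolate may be used up by self-condensation and protonation at the temperature that entry of palladium into the electron-rich, doubly ortho-flanked C–Br bond requires. The fallback sets out from 6 and comes back at 9; it reverses the polarity of the two partners. Miyaura borylation of 6 (B2pin2, Pd(dppf)Cl2, KOAc, dioxane, 90 °C), which involves no fragile nucleophile and can be heated freely, should give the pinacol boronate tert-butyl (E)-3-[4-(benzyloxy)-3-{[3,4-bis(benzyloxy)benzyl]oxy}-2-(4,4,5,5-tetramethyl-1,3,2-dioxaborolan-2-yl)phenyl]acrylate F4. Suzuki–Miyaura coupling of F4 with benzyl bromoacetate 7 (Pd(OAc)2, P(o-tol)3, K3PO4, THF/H2O, rt), in which zerovalent palladium now enters the reactive C–Br bond of the bromoacetate, should then give 9.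

Step 12. The Lewis acid may attack the methyl ester or ionise the benzylic C2–O1 bond before the slower benzyl ester has been cleaved. The fallback sets out from 17 and comes back at 18; it replaces Lewis-acid dealkylation by catalytic transfer hydrogenolysis (Pd/C, 1,4-cyclohexadiene, EtOH/DMF, rt). This reaction type has precedent for removing benzyl groups from caffeate-type esters without saturating the conjugated double bond when the hydrogen donor is kept limiting. The reaction would be stopped as soon as the last benzyl group has gone so that the C2–O1 bond is not hydrogenolysed. It makes no compound outside the list (entry F0).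

Further compounds
F1 | step 6 | racemic benzyl (2S*,3R*)-7-(benzyloxy)-2-[3,4-bis(benzyloxy)phenyl]-4-[(E)-3-tert-butoxy-3-oxoprop-1-en-1-yl]-2,3-dihydro-1-benzofuran-3-carboxylate (cis, both enantiomers) | CC(C)(C)OC(=O)/C=C/c1ccc(OCc3ccccc3)c2c1[C@@H](C(=O)OCc1ccccc1)[C@@H](c1ccc(OCc3ccccc3)c(OCc3ccccc3)c1)O2.CC(C)(C)OC(=O)/C=C/c1ccc(OCc3ccccc3)c2c1[C@H](C(=O)OCc1ccccc1)[C@H](c1ccc(OCc3ccccc3)c(OCc3ccccc3)c1)O2
F2 | step 6 | racemic benzyl (2S*,3S*)-7-(benzyloxy)-2-[3,4-bis(benzyloxy)phenyl]-4-[(E)-3-tert-butoxy-3-oxoprop-1-en-1-yl]-2,3-dihydro-1-benzofuran-3-carboxylate (trans, both enantiomers) | CC(C)(C)OC(=O)/C=C/c1ccc(OCc3ccccc3)c2c1[C@H](C(=O)OCc1ccccc1)[C@@H](c1ccc(OCc3ccccc3)c(OCc3ccccc3)c1)O2.CC(C)(C)OC(=O)/C=C/c1ccc(OCc3ccccc3)c2c1[C@@H](C(=O)OCc1ccccc1)[C@H](c1ccc(OCc3ccccc3)c(OCc3ccccc3)c1)O2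
F3 | step 6 | benzyl (2R,3R)-7-(benzyloxy)-2-[3,4-bis(benzyloxy)phenyl]-4-[(E)-3-tert-butoxy-3-oxoprop-1-en-1-yl]-2,3-dihydro-1-benzofuran-3-carboxylate (enantiomer of 12) | CC(C)(C)OC(=O)/C=C/c1ccc(OCc3ccccc3)c2c1[C@@H](C(=O)OCc1ccccc1)[C@H](c1ccc(OCc3ccccc3)c(OCc3ccccc3)c1)O2
F4 | step 4 | tert-butyl (E)-3-[4-(benzyloxy)-3-{[3,4-bis(benzyloxy)benzyl]oxy}-2-(4,4,5,5-tetramethyl-1,3,2-dioxaborolan-2-yl)phenyl]acrylate | CC(C)(C)OC(=O)/C=C/c1ccc(OCc2ccccc2)c(OCc2ccc(OCc3ccccc3)c(OCc3ccccc3)c2)c1B1OC(C)(C)C(C)(C)O1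
F0 | step 12 | none | none
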